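I decided to commit to no mechanism and to carry one number from the earlier runs to the north flask.

| flask | starting material | partner | free catalyst | time |
|---|---|---|---|---|
| south | 150 mM | 150 mM | 0.300 mM |  |
| west | 150 mM | 450 mM | 0.300 mM |  |
| south-west | 300 mM | 150 mM | 0.300 mM |  |
| north | 150 mM | 1100 mM | 0.300 mM | 5.2 h |

| south run: time / h | south run: [starting material] / mM | west run: time / h | west run: [starting material] / mM | south-west run: time / h | south-west run: [starting material] / mM |
|---|---|---|---|---|---|
| 0.21 | 144.8 | 0.21 | 135.5 | 0.21 | 291.2 |
| 0.47 | 139.8 | 0.47 | 123.3 | 0.47 | 284.2 |
| 1.0 | 132.5 | 1.0 | 104.9 | 1.0 | 270.3 |
| 2.3 | 122.6 | 2.3 | 83.4 | 2.3 | 252.6 |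
| 5.2 | 117.8 | 5.2 | 72.3 | 5.2 | 243.6 |

(scatter of a reading: 0.8 mM)

- order of the initial rate in [partner], near the charge of the south run, the rate being that where two percent of its starting material are target
- order of the initial rate in [starting material], near the charge of the south run, the rate being that where two percent of its starting material are target (one fixed amount of target, the same in the runs compared)
- starting material in the north run at 5.2 h, as a share of the starting material charged

- Overall: starting material + partner -> target, with free catalyst as catalyst.
- Constant volume, constant temperature.
- Bound and free are read together.
- An order is taken over about fifteen percent of the charge, up and down.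

Each curve flattened with both reactants present: the south run lost 4.80 mM of starting material between 2.3 h and 5.2 h, and 117.8 mM still remained. So I summed each small loss of starting material, divided by the product of starting material and partner at that moment, from the charge up to 5.2 h, and called this the exposure. With equal charges it is one over the starting material left minus one over the charge. With unequal charges it is the logarithm of the end ratio of partner to starting material over the start ratio, divided by the difference of the charges.

The south, west and south-west runs gave 1.82 M⁻¹, 1.80 M⁻¹ and 1.76 M⁻¹, so I took their mean, the exposure at 5.2 h for this catalyst charge, 1.79 M⁻¹, and assumed that the north flask would receive the same.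

In the north flask partner is charged at 1100 mM, more than the 150 mM of starting material, so that flask is nearly pseudo-first-order. Holding partner at its charge gave a lower bound of 13.9% of the starting material left. Holding it at its floor, 950 mM, gave an upper bound of 18.2%. The exact integral gave 16.1%. The plain mean of partner's two ends, 1040 mM, gave 15.5%, an error of 0.55 percentage points. Using the lowest and highest exposures narrowed my bracket to 15.7% to 16.7%.

The forecast gave orders of 1 in partner and 0.85 in starting material and, “allowing slight saturation”, 17% for the north run, which is within my wide bracket but higher than the top of my narrow one.

The simulation gave orders of 1.0 and 0.89 and left 15.9% in the north run, within the narrow bracket.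

    free catalyst + starting material ⇌ catalyst-substrate complex, settled at all times (1.220 M⁻¹)
    catalyst-substrate complex + partner ⇌ ternary complex, settled at all times (2.920 M⁻¹)
    ternary complex → target + free catalyst (1638 h⁻¹)
    free catalyst + impurity → spent catalyst
    free catalyst → spent catalyst (0.7956 h⁻¹)

The north result corresponds to an exposure of 1.81 M⁻¹, beside the 1.79 M⁻¹ carried from the earlier runs. Impurity took 0.0454 mM of free catalyst at once, and then the ternary complex gave target and free catalyst with a rate constant of 1640 h⁻¹ while free catalyst went to spent catalyst with a rate constant of 0.796 h⁻¹. In the west run, target reached half of the starting material charged at 3.82 h, when the exposure had come to 1.70 M⁻¹, which is nearly all of the 1.79 M⁻¹ carried from the earlier runs.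

Readings and results come from a simulation on assumed constants, and the scatter is random.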